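The runs are calculated for an exercise; noise was put on by code.

If we want what a flask of this ligand exchange holds late on, we first ask which of its settings count separately.

| flask | starting complex | incoming ligand | remark | time |
|---|---|---|---|---|
| green | 0.40 M | 0.40 M | run made earlier |  |
| blue | 0.60 M | 0.40 M | run made earlier |  |
| violet | 0.80 M | 0.80 M | run made earlier |  |
| flask | 0.80 M | 0.400 M |  | 8.0 h |

| run | time / h | complex with one exchanged / % |
|---|---|---|
| green | 1.50 | 33 |
| green | 3.00 | 25 |
| green | 5.00 | 20 |
| green | 6.00 | 14 |
| green | 8.00 | 17 |
| green | 10.0 | 17 |
| blue | 0.833 | 29 |
| blue | 1.33 | 27 |
| blue | 2.00 | 24 |
| blue | 4.00 | 16 |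
| blue | 6.00 | 12 |
| blue | 10.0 | 9 |
| violet | 0.833 | 31 |
| violet | 1.33 | 27 |
| violet | 2.50 | 17 |
| violet | 5.00 | 12 |
| violet | 10.0 | 9 |

(each reading ± 2 percentage points)

- percentages count the starting complex that a species holds: one side product counts as two
- on the list of suspects stand: complex with one exchanged + incoming ligand <-> leaving ligand + complex with two exchanged; starting complex + incoming ligand <-> leaving ligand + complex with one exchanged; starting complex + complex with one exchanged -> side product

- equivalents of incoming ligand to starting complex, everything else as given, that leave most complex with one exchanged at 8.0 h
- the amount of complex with one exchanged then, in percent of the starting complex charged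
- the amount of complex with one exchanged with the amounts as given

Two readings seem contradictory: green and violet are both charged at one equivalent, yet after 10.0 h green reads 17% and violet 9%. But each suspect step is bimolecular, so doubling every charge doubles each rate of change in percent, and violet runs the same course in half the time. The clock is therefore charged [starting complex] times time, which in our flask is 384 M·min; we call it the dose. At one temperature, flasks of these steps charged without leaving ligand, with equal equivalents and equal dose, hold equal percentages. At a dose of 120 M·min green reads 20% and violet 17%; at 240 M·min they read 17% and 12%, gaps that two readings scattering by 2 percentage points can give. Violet's last reading simply stands further along, at 480 M·min.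

A reading close to our flask is blue at 10.0 h: dose 360 M·min, 0.667 equivalents, 9%. Our flask has 0.500 equivalents, incoming ligand being the limiting reagent, and scaling blue crudely by equivalents we expect 6.75%.

The forecast, holding that “Excess ligand consumes the starting complex and so suppresses the side reaction”, gives 7.5% as charged, more than our figure, and 25% at 4 equiv.

The flask gives 7.46% as charged and 12.1% at 3.22 equiv.

    complex with one exchanged + incoming ligand ⇌ leaving ligand + complex with two exchanged (K = 1.80, k = 0.260 M⁻¹ h⁻¹)
    starting complex + incoming ligand ⇌ leaving ligand + complex with one exchanged (K = 0.390, k = 3.20 M⁻¹ h⁻¹)
    starting complex + complex with one exchanged → side product (k = 0.410 M⁻¹ h⁻¹)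

At the flask's dose of 384 M·min, complex with one exchanged is made at 0.430 of the rate at which it is used, each step taken net. The step from starting complex and incoming ligand to complex with one exchanged, taken by itself and both ways together, relaxes at that time with a half-life of 0.158 h, short against 8.0 h. The neighbour with 0.32 M of starting complex has 1.25 equiv and a dose of 154 M·min, between green's readings at 6.00 h and 8.00 h; their mean, scaled from one equivalent, gives 19.4%. Computed, it holds 18.8%.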